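The plan cuts ring B at C1'-C6' and C2'-C3'. From C1' to C4' this ring alternates carbon, oxygen, carbon, oxygen without a gap, and C3'/C4' are shared with ring D. Read backwards, C3'-C4'-C5'-C6' with ring D attached is what a prenal-annulated 4-oxy-2-pyrone leaves behind after losing CO2, while C1'-C2' is an oxygenated alkyne. One cycloaddition/decarboxylation therefore assembles the whole arene with all four substituents placed by polarity. The precursors are a bicyclic pyranopyranone and a TIPS ynol ether bearing a silyloxyethyl arm. That arm becomes an arylacetic acid, an oxazolidinone sets C3, and phloroglucinol supplies ring A before acylative closure of ring C.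

Key step: step 3

Remark: the stereocentre in the target SMILES reads as 3R (C4 > C2 > C1' > H), which fixes the (S)-4-benzyl auxiliary; 4-hydroxy-2H-pyran-2-one and the TBS ether of but-3-yn-1-ol are taken as catalogue compounds.

Step 1
Reactants: 1 4-hydroxy-2H-pyran-2-one; 2 prenal (3-methylbut-2-enal)
Product: 4 2,2-dimethyl-2H,5H-pyrano[4,3-b]pyran-5-one, via oxatriene 3 (not isolated)
Conditions: ethylenediammonium diacetate (10 mol %), CH2Cl2, rt to 40 °C
Reagents that add atoms: none
Why: Knoevenagel condensation at the nucleophilic C3 of the hydroxypyrone followed by oxa-6π electrocyclisation of 3 (formal [3+3] annulation) is the standard entry to 2H-pyrano[4,3-b]pyran-5-ones, and closure through the C4 oxygen keeps the 2-pyrone intact.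

Step 2
Reactants: 5 4-(tert-butyldimethylsilyloxy)but-1-yne
Product: 8 4-(tert-butyldimethylsilyloxy)-1-(triisopropylsilyloxy)but-1-yne, via lithium acetylide 6 (not isolated), via lithium ynolate 7 (not isolated)
Conditions: n-BuLi, THF, −78 °C; LiOOt-Bu (from t-BuOOH and LiN(SiMe3)2, THF, −78 °C), −78 to 0 °C; TIPSOTf, −78 to 0 °C
Reagents that add atoms: tert-butyl hydroperoxide CC(C)(C)OO; triisopropylsilyl trifluoromethanesulfonate CC(C)[Si](OS(=O)(=O)C(F)(F)F)(C(C)C)C(C)C
Why: Oxygenation of a lithium acetylide by lithium tert-butyl peroxide gives the ynolate, which the bulky silyl triflate traps on oxygen (acetylide oxidation/O-silylation route to siloxyalkynes), and the TBS ether is inert to these bases.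

Step 3
Reactants: 4 2,2-dimethyl-2H,5H-pyrano[4,3-b]pyran-5-one; 8 4-(tert-butyldimethylsilyloxy)-1-(triisopropylsilyloxy)but-1-yne
Product: 10 6-[2-(tert-butyldimethylsilyloxy)ethyl]-5-(triisopropylsilyloxy)-2,2-dimethyl-2H-chromene, via bridged lactone 9 (not isolated)
Conditions: 8 (1.5 equiv), AgNTf2 (10 mol %), 4 Å MS, ClCH2CH2Cl, rt to 60 °C, dark
Reagents that add atoms: none
Why: AgNTf2 polarises the ynol ether so that its carbon remote from oxygen attacks C7 of 4 (C6 of the pyrone, the open end of the conjugated acceptor) and the developing silyl ketenium carbon is closed onto C4a (pyrone C3), in one asynchronous event or in two stages, giving oxabicyclo[2.2.2]octadienone 9, which expels CO2 by retro-[4+2] and aromatises. The closest known reaction type is the Diels-Alder/decarboxylation benzannulation of 2-pyrones with alkynes, taken together with silver-promoted inverse-demand additions of siloxyalkynes to electron-poor heterodienes; the ring D oxygen makes 4 a weaker acceptor than those dienes, hence the Lewis acid, the excess of 8 and the gentle heating. Ring B is closed in a [4+2] mode, C1'-C6' and C2'-C3' being formed in the same operation while ring D rides along untouched. The two bridgehead stereocentres of 9 vanish with the CO2, so nothing stereochemical has to be controlled. Regioselectivity (oxygen at C2', side chain at C1') is needed and is secured twice over, since the nucleophilic alkyne carbon matches the electrophilic pyrone C6 and the cationic siloxy carbon matches pyrone C3, which the 4-oxygen makes the most nucleophilic ring carbon. Periselectivity over [2+2] addition is secured because only the [4+2] adduct has the irreversible CO2 exit to an arene.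

Step 4
Reactants: 10 6-[2-(tert-butyldimethylsilyloxy)ethyl]-5-(triisopropylsilyloxy)-2,2-dimethyl-2H-chromene
Product: 11 2-[2,2-dimethyl-5-(triisopropylsilyloxy)-2H-chromen-6-yl]ethanol
Conditions: camphorsulfonic acid (10 mol %), MeOH/CH2Cl2, 0 °C
Reagents that add atoms: none
Why: Acid-catalysed methanolysis removes a primary alkyl TBS ether far faster than a doubly ortho-flanked aryl TIPS ether (selective desilylation), and the short cold exposure spares the chromene.

Step 5
Reactants: 11 2-[2,2-dimethyl-5-(triisopropylsilyloxy)-2H-chromen-6-yl]ethanol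
Product: 13 2-[2,2-dimethyl-5-(triisopropylsilyloxy)-2H-chromen-6-yl]acetic acid, via arylacetaldehyde 12 (not isolated)
Conditions: 2,2,6,6-tetramethylpiperidin-1-oxyl (TEMPO, 20 mol %), PhI(OAc)2 (2.2 equiv), MeCN/H2O, rt
Reagents that add atoms: water O
Why: Oxoammonium-mediated oxidation takes the primary alcohol through 12 and its hydrate to the acid under near-neutral conditions that leave the chromene alkene and the silyl ether alone.

Step 6
Reactants: 13 2-[2,2-dimethyl-5-(triisopropylsilyloxy)-2H-chromen-6-yl]acetic acid; 14 (S)-4-benzyloxazolidin-2-one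
Product: 16 (S)-4-benzyl-3-{2-[2,2-dimethyl-5-(triisopropylsilyloxy)-2H-chromen-6-yl]acetyl}oxazolidin-2-one, via mixed pivalic anhydride 15 (not isolated)
Conditions: PivCl, Et3N, THF, −20 °C; then 14, LiCl, rt
Reagents that add atoms: none
Why: Mixed-anhydride N-acylation of the oxazolidinone under LiCl/Et3N needs no strong base, and attack falls on the less hindered arylacetyl carbonyl of 15.

Step 7
Reactants: 16 (S)-4-benzyl-3-{2-[2,2-dimethyl-5-(triisopropylsilyloxy)-2H-chromen-6-yl]acetyl}oxazolidin-2-one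
Product: 18 (S)-4-benzyl-3-{(R)-2-[2,2-dimethyl-5-(triisopropylsilyloxy)-2H-chromen-6-yl]-3-hydroxypropanoyl}oxazolidin-2-one, via titanium enolate 17 (not isolated)
Conditions: TiCl4 (1.05 equiv), i-Pr2NEt (1.1 equiv), CH2Cl2, 0 °C; then 1,3,5-trioxane, TiCl4 (1.05 equiv), 0 °C; aq NH4Cl
Reagents that add atoms: 1,3,5-trioxane C1OCOCO1
Why: Soft enolisation gives the chelated Z-enolate 17, which TiCl4-activated formaldehyde attacks on the face opposite the benzyl group (auxiliary-controlled hydroxymethylation, an aldol-type reaction), setting the future C3 as R.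

Step 8
Reactants: 19 phloroglucinol
Product: 20 3,5-bis(triisopropylsilyloxy)phenol
Conditions: TIPSCl (2.0 equiv), imidazole, DMF, 0 °C to rt; chromatography
Reagents that add atoms: triisopropylsilyl chloride CC(C)[Si](Cl)(C(C)C)C(C)C
Why: Silylation of phloroglucinol occurs only on oxygen and the bis-ether is separated from the other, recyclable silylation levels (statistical O-silylation), TIPS being chosen because it survives LiOOH and later falls together with the 2'-O-TIPS group.

Step 9
Reactants: 18 (S)-4-benzyl-3-{(R)-2-[2,2-dimethyl-5-(triisopropylsilyloxy)-2H-chromen-6-yl]-3-hydroxypropanoyl}oxazolidin-2-one; 20 3,5-bis(triisopropylsilyloxy)phenol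
Product: 21 (S)-4-benzyl-3-{(R)-3-[3,5-bis(triisopropylsilyloxy)phenoxy]-2-[2,2-dimethyl-5-(triisopropylsilyloxy)-2H-chromen-6-yl]propanoyl}oxazolidin-2-one
Conditions: PPh3, DIAD (added last, slowly), toluene, 0 °C to rt
Reagents that add atoms: none
Why: Mitsunobu etherification displaces the activated primary hydroxyl with the phenol without touching the stereocentre, whose C-H bond is held out of alignment with the imide carbonyl by allylic strain, so elimination should stay minor.

Step 10
Reactants: 21 (S)-4-benzyl-3-{(R)-3-[3,5-bis(triisopropylsilyloxy)phenoxy]-2-[2,2-dimethyl-5-(triisopropylsilyloxy)-2H-chromen-6-yl]propanoyl}oxazolidin-2-one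
Product: 23 (R)-3-[3,5-bis(triisopropylsilyloxy)phenoxy]-2-[2,2-dimethyl-5-(triisopropylsilyloxy)-2H-chromen-6-yl]propanoic acid, via lithium percarboxylate 22 (not isolated)
Conditions: LiOH, H2O2, THF/H2O, 0 °C; Na2SO3; then 1 M HCl to pH 3, 0 °C
Reagents that add atoms: hydrogen peroxide OO
Why: Hydroperoxide attacks the exocyclic imide carbonyl selectively (LiOOH auxiliary cleavage), 22 is reduced by sulfite before acidification so that no peracid meets the chromene, and the cold, weakly basic medium should neither epimerise nor eliminate.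

Step 11
Reactants: 23 (R)-3-[3,5-bis(triisopropylsilyloxy)phenoxy]-2-[2,2-dimethyl-5-(triisopropylsilyloxy)-2H-chromen-6-yl]propanoic acid
Product: 25 (R)-3-[2,2-dimethyl-5-(triisopropylsilyloxy)-2H-chromen-6-yl]-5,7-bis(triisopropylsilyloxy)chroman-4-one, via acid chloride 24 (not isolated)
Conditions: 1-chloro-N,N,2-trimethylprop-1-en-1-amine, CH2Cl2, 0 °C; then SnCl4, −78 °C; cold aq NaHCO3
Reagents that add atoms: none
Why: Intramolecular Friedel-Crafts acylation closes six-membered ring C at either of the two equivalent positions ortho to the ether oxygen of the triply oxygen-activated ring A, and base-free chloride formation plus −78 °C guard the configuration at C3.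

Step 12
Reactants: 25 (R)-3-[2,2-dimethyl-5-(triisopropylsilyloxy)-2H-chromen-6-yl]-5,7-bis(triisopropylsilyloxy)chroman-4-one
Product: 26 (R)-5,7-dihydroxy-3-(5-hydroxy-2,2-dimethyl-2H-chromen-6-yl)chroman-4-one (CNP0235388.1)
Conditions: TBAF, AcOH (equimolar, 4 equiv each), THF, 0 °C
Reagents that add atoms: none
Why: Fluoride cleaves all three aryl TIPS ethers (global desilylation), and the acetic acid buffer keeps the medium from enolising C3-H of the isoflavanone, so the R configuration is retained.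

Compound list
1 | 4-hydroxy-2H-pyran-2-one | O=c1cc(O)cco1 | starting material
2 | prenal (3-methylbut-2-enal) | CC(C)=CC=O | starting material
3 | (E)-3-(3-methylbut-2-en-1-ylidene)-2H-pyran-2,4(3H)-dione (oxatriene, formed in situ) | CC(C)=C/C=C1\C(=O)C=COC1=O | intermediate
4 | 2,2-dimethyl-2H,5H-pyrano[4,3-b]pyran-5-one | CC1(C)C=CC2=C(C=COC2=O)O1 | intermediate
5 | 4-(tert-butyldimethylsilyloxy)but-1-yne | C#CCCO[Si](C)(C)C(C)(C)C | starting material
6 | lithium 4-(tert-butyldimethylsilyloxy)but-1-yn-1-ide (formed in situ) | [Li]C#CCCO[Si](C)(C)C(C)(C)C | intermediate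
7 | lithium 4-(tert-butyldimethylsilyloxy)but-1-yn-1-olate (formed in situ) | [Li]OC#CCCO[Si](C)(C)C(C)(C)C | intermediate
8 | 4-(tert-butyldimethylsilyloxy)-1-(triisopropylsilyloxy)but-1-yne | CC(C)[Si](OC#CCCO[Si](C)(C)C(C)(C)C)(C(C)C)C(C)C | intermediate
9 | [4+2] adduct, racemic: C4a and C7 of 4 bridged by C(OTIPS)=C(CH2CH2OTBS), siloxy carbon on C4a, O-C(=O) bridge retained (formed in situ) | CC1(C)C=CC23C(=O)OC(C=C2O1)C(CCO[Si](C)(C)C(C)(C)C)=C3O[Si](C(C)C)(C(C)C)C(C)C | intermediate
10 | 6-[2-(tert-butyldimethylsilyloxy)ethyl]-5-(triisopropylsilyloxy)-2,2-dimethyl-2H-chromene | CC1(C)C=Cc2c(ccc(CCO[Si](C)(C)C(C)(C)C)c2O[Si](C(C)C)(C(C)C)C(C)C)O1 | intermediate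
11 | 2-[2,2-dimethyl-5-(triisopropylsilyloxy)-2H-chromen-6-yl]ethanol | CC1(C)C=Cc2c(ccc(CCO)c2O[Si](C(C)C)(C(C)C)C(C)C)O1 | intermediate
12 | 2-[2,2-dimethyl-5-(triisopropylsilyloxy)-2H-chromen-6-yl]acetaldehyde (formed in situ) | CC1(C)C=Cc2c(ccc(CC=O)c2O[Si](C(C)C)(C(C)C)C(C)C)O1 | intermediate
13 | 2-[2,2-dimethyl-5-(triisopropylsilyloxy)-2H-chromen-6-yl]acetic acid | CC1(C)C=Cc2c(ccc(CC(=O)O)c2O[Si](C(C)C)(C(C)C)C(C)C)O1 | intermediate
14 | (S)-4-benzyloxazolidin-2-one | O=C1N[C@@H](Cc2ccccc2)CO1 | starting material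
15 | mixed anhydride of 13 and pivalic acid (formed in situ) | CC1(C)C=Cc2c(ccc(CC(=O)OC(=O)C(C)(C)C)c2O[Si](C(C)C)(C(C)C)C(C)C)O1 | intermediate
16 | (S)-4-benzyl-3-{2-[2,2-dimethyl-5-(triisopropylsilyloxy)-2H-chromen-6-yl]acetyl}oxazolidin-2-one | CC1(C)C=Cc2c(ccc(CC(=O)N3[C@@H](Cc4ccccc4)COC3=O)c2O[Si](C(C)C)(C(C)C)C(C)C)O1 | intermediate
17 | Z-trichlorotitanium enolate of 16 (formed in situ) | CC1(C)C=Cc2c(ccc(/C=C(\O[Ti](Cl)(Cl)Cl)N3[C@@H](Cc4ccccc4)COC3=O)c2O[Si](C(C)C)(C(C)C)C(C)C)O1 | intermediate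
18 | (S)-4-benzyl-3-{(R)-2-[2,2-dimethyl-5-(triisopropylsilyloxy)-2H-chromen-6-yl]-3-hydroxypropanoyl}oxazolidin-2-one | CC1(C)C=Cc2c(ccc([C@H](CO)C(=O)N3[C@@H](Cc4ccccc4)COC3=O)c2O[Si](C(C)C)(C(C)C)C(C)C)O1 | intermediate
19 | phloroglucinol | Oc1cc(O)cc(O)c1 | starting material
20 | 3,5-bis(triisopropylsilyloxy)phenol | Oc1cc(O[Si](C(C)C)(C(C)C)C(C)C)cc(O[Si](C(C)C)(C(C)C)C(C)C)c1 | intermediate
21 | (S)-4-benzyl-3-{(R)-3-[3,5-bis(triisopropylsilyloxy)phenoxy]-2-[2,2-dimethyl-5-(triisopropylsilyloxy)-2H-chromen-6-yl]propanoyl}oxazolidin-2-one | CC1(C)C=Cc2c(ccc([C@H](COc3cc(O[Si](C(C)C)(C(C)C)C(C)C)cc(O[Si](C(C)C)(C(C)C)C(C)C)c3)C(=O)N3[C@@H](Cc4ccccc4)COC3=O)c2O[Si](C(C)C)(C(C)C)C(C)C)O1 | intermediate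
22 | lithium (R)-percarboxylate corresponding to acid 23 (formed in situ) | CC1(C)C=Cc2c(ccc([C@H](COc3cc(O[Si](C(C)C)(C(C)C)C(C)C)cc(O[Si](C(C)C)(C(C)C)C(C)C)c3)C(=O)OO[Li])c2O[Si](C(C)C)(C(C)C)C(C)C)O1 | intermediate
23 | (R)-3-[3,5-bis(triisopropylsilyloxy)phenoxy]-2-[2,2-dimethyl-5-(triisopropylsilyloxy)-2H-chromen-6-yl]propanoic acid | CC1(C)C=Cc2c(ccc([C@H](COc3cc(O[Si](C(C)C)(C(C)C)C(C)C)cc(O[Si](C(C)C)(C(C)C)C(C)C)c3)C(=O)O)c2O[Si](C(C)C)(C(C)C)C(C)C)O1 | intermediate
24 | (R)-acid chloride of 23 (formed in situ) | CC1(C)C=Cc2c(ccc([C@H](COc3cc(O[Si](C(C)C)(C(C)C)C(C)C)cc(O[Si](C(C)C)(C(C)C)C(C)C)c3)C(=O)Cl)c2O[Si](C(C)C)(C(C)C)C(C)C)O1 | intermediate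
25 | (R)-3-[2,2-dimethyl-5-(triisopropylsilyloxy)-2H-chromen-6-yl]-5,7-bis(triisopropylsilyloxy)chroman-4-one | CC1(C)C=Cc2c(ccc([C@@H]3COc4cc(O[Si](C(C)C)(C(C)C)C(C)C)cc(O[Si](C(C)C)(C(C)C)C(C)C)c4C3=O)c2O[Si](C(C)C)(C(C)C)C(C)C)O1 | intermediate
26 | (R)-5,7-dihydroxy-3-(5-hydroxy-2,2-dimethyl-2H-chromen-6-yl)chroman-4-one | CC1(C)C=Cc2c(ccc([C@@H]3COc4cc(O)cc(O)c4C3=O)c2O)O1 | target

Total step count: 12. Longest linear sequence: 10 (step 1 or 2, then 3, 4, 5, 6, 7, 9, 10, 11, 12).

Steps most likely to fail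

Step 3. Both partners are electron-rich. The cycloaddition may therefore be too slow to compete with silver- or acid-induced consumption of the ynol ether (hydration, oligomerisation) or with [2+2] addition.
- The fallback buys ring B instead of building it. It sets out from prenal 2 and comes back at alcohol 11.
- Prenal 2 is condensed with purchased 2,4-dihydroxybenzaldehyde F1 (Ca(OH)2, MeOH, rt). Aldol-type condensation at C3 gives the quinone methide F2, which electrocyclises through the unchelated 4-oxygen to 5-hydroxy-2,2-dimethyl-2H-chromene-6-carbaldehyde F3.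
- Silylation (TIPSOTf, 2,6-lutidine, CH2Cl2) gives 5-(triisopropylsilyloxy)-2,2-dimethyl-2H-chromene-6-carbaldehyde F4.
- Wittig methylenation (MePPh3Br, KOt-Bu, THF) gives 6-ethenyl-5-(triisopropylsilyloxy)-2,2-dimethyl-2H-chromene F5.
- 9-BBN adds to the terminal alkene in preference to the hindered chromene alkene, giving the B-alkyl-9-borabicyclononane F6. NaBO3 in THF/H2O oxidises this to 11.

Step 9. The hydroxyl that is activated lies beta to an imide and next to a benzylic C-H. This invites β-elimination, and conjugate re-addition of the phenol would then erode the configuration at the future C3.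
- The fallback forms the aryl-oxygen bond instead of the alkyl-oxygen bond, so the hydroxyl never becomes a leaving group. It sets out from alcohol 18 and comes back at 21.
- Purchased 5-bromobenzene-1,3-diol F7 is silylated (TIPSCl, imidazole, DMF) to 1-bromo-3,5-bis(triisopropylsilyloxy)benzene F8.
- Bromine-lithium exchange (n-BuLi, THF, −78 °C) gives [3,5-bis(triisopropylsilyloxy)phenyl]lithium F9. B(Oi-Pr)3 converts it into diisopropyl [3,5-bis(triisopropylsilyloxy)phenyl]boronate F10, and mild aqueous acid gives [3,5-bis(triisopropylsilyloxy)phenyl]boronic acid F11.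
- Chan-Lam coupling of F11 with 18 (Cu(OAc)2, 4-(dimethylamino)pyridine, 4 Å MS, O2, CH2Cl2, rt) gives 21.

Step 11. Enolisation or ketene formation at the activated acyl stage, or enolisation of the tin-bound ketone, would erode the configuration at C3. Participation of the 2'-silyloxy oxygen at the acyl carbon would also cost material.
- The fallback resets the stereocentre by catalyst control instead of carrying it through. It sets out from 25 of eroded enantiopurity and comes back at 25.
- The first operation is asymmetric transfer hydrogenation under dynamic kinetic resolution (RuCl[(R,R)-TsDPEN](p-cymene), HCO2H/Et3N, CH2Cl2, rt to 40 °C).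
- The amine equilibrates C3 while the catalyst reduces the 3R ketone to the 4R alcohol. This should give (3R,4R)-cis-3-[2,2-dimethyl-5-(triisopropylsilyloxy)-2H-chromen-6-yl]-5,7-bis(triisopropylsilyloxy)chroman-4-ol F12.
- Dess-Martin periodinane with NaHCO3 in CH2Cl2 reoxidises C4 without touching C3.

Further compounds
F1 | step 3 | 2,4-dihydroxybenzaldehyde (purchased) | O=Cc1ccc(O)cc1O
F2 | step 3 | 2-hydroxy-3-(3-methylbut-2-en-1-ylidene)-4-oxocyclohexa-1,5-diene-1-carbaldehyde (quinone methide, formed in situ) | CC(C)=C/C=C1\C(=O)C=CC(C=O)=C1O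
F3 | step 3 | 5-hydroxy-2,2-dimethyl-2H-chromene-6-carbaldehyde | CC1(C)C=Cc2c(ccc(C=O)c2O)O1
F4 | step 3 | 5-(triisopropylsilyloxy)-2,2-dimethyl-2H-chromene-6-carbaldehyde | CC1(C)C=Cc2c(ccc(C=O)c2O[Si](C(C)C)(C(C)C)C(C)C)O1
F5 | step 3 | 6-ethenyl-5-(triisopropylsilyloxy)-2,2-dimethyl-2H-chromene | CC1(C)C=Cc2c(ccc(C=C)c2O[Si](C(C)C)(C(C)C)C(C)C)O1
F6 | step 3 | 9-{2-[2,2-dimethyl-5-(triisopropylsilyloxy)-2H-chromen-6-yl]ethyl}-9-borabicyclo[3.3.1]nonane (formed in situ) | CC1(C)C=Cc2c(ccc(CCB3C4CCCC3CCC4)c2O[Si](C(C)C)(C(C)C)C(C)C)O1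
F7 | step 9 | 5-bromobenzene-1,3-diol (purchased) | Oc1cc(O)cc(Br)c1
F8 | step 9 | 1-bromo-3,5-bis(triisopropylsilyloxy)benzene | Brc1cc(O[Si](C(C)C)(C(C)C)C(C)C)cc(O[Si](C(C)C)(C(C)C)C(C)C)c1
F9 | step 9 | [3,5-bis(triisopropylsilyloxy)phenyl]lithium (formed in situ) | [Li]c1cc(O[Si](C(C)C)(C(C)C)C(C)C)cc(O[Si](C(C)C)(C(C)C)C(C)C)c1
F10 | step 9 | diisopropyl [3,5-bis(triisopropylsilyloxy)phenyl]boronate (formed in situ) | CC(C)OB(OC(C)C)c1cc(O[Si](C(C)C)(C(C)C)C(C)C)cc(O[Si](C(C)C)(C(C)C)C(C)C)c1
F11 | step 9 | [3,5-bis(triisopropylsilyloxy)phenyl]boronic acid | OB(O)c1cc(O[Si](C(C)C)(C(C)C)C(C)C)cc(O[Si](C(C)C)(C(C)C)C(C)C)c1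
F12 | step 11 | (3R,4R)-3-[2,2-dimethyl-5-(triisopropylsilyloxy)-2H-chromen-6-yl]-5,7-bis(triisopropylsilyloxy)chroman-4-ol | CC1(C)C=Cc2c(ccc([C@@H]3COc4cc(O[Si](C(C)C)(C(C)C)C(C)C)cc(O[Si](C(C)C)(C(C)C)C(C)C)c4[C@@H]3O)c2O[Si](C(C)C)(C(C)C)C(C)C)O1
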